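Side-chain carbons are numbered C1′–C36′ outward from the ring.

**Retrosynthetic overview**
- Last bond: ring–chain C1′–C2′, by Zr-catalysed methylalumination of a C43 terminal enyne and Ni-catalysed coupling with 2-(chloromethyl)-3-methyl-1,4-naphthoquinone. No ring is formed in the route; the naphthoquinone bicycle comes intact from menadione.
- Key disconnection: C12′–C13′ and C24′–C25′ are cut together around a hydroxy-farnesyl sulfone linchpin. Farnesyl C1, electrophilic in farnesyl bromide, reacts twice as a sulfonyl-stabilised carbanion in one flask: first from the linchpin onto a chiral primary iodide, then from farnesyl phenyl sulfone onto the linchpin's own in-situ tosylate.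
- Both sulfones are then removed together by Pd-catalysed hydride transfer.
- Chiral iodide: (R)-citronellyl bromide supplies C7′; allylic oxidation and a catalyst-controlled asymmetric hydrogenation set C11′; a silyl-propargyl anion adds C2′–C4′.

Assumption: the SMILES is read as 7′R,11′S (the same spatial sense as natural phytol), and (2E,6E)-farnesyl bromide and (R)-citronellyl bromide are taken as catalogue items.

**Route**

Step 1
Reactants: 1 (2E,6E)-farnesyl bromide
Product: 2 (2E,6E)-farnesyl phenyl sulfone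
Conditions: PhSO2Na (1.3 eq), DMF, 0 °C → rt, 12 h
Reagents that add atoms: sodium benzenesulfinate, [Na+].[O-]S(=O)c1ccccc1
Why: SN2 S-alkylation of the sulfinate at the primary allylic bromide gives the sulfone without touching the olefin geometry.

Step 2
Reactants: 2 (2E,6E)-farnesyl phenyl sulfone
Product: 3 (2E,6E,10E)-2,6,10-trimethyl-12-(phenylsulfonyl)dodeca-2,6,10-trien-1-ol
Conditions: SeO2 (0.5 eq), t-BuOOH (70% aq., 3 eq), salicylic acid (0.1 eq), CH2Cl2, 0 °C → rt, 24–36 h; recovered 2 recycled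
Reagents that add atoms: tert-butyl hydroperoxide, CC(C)(C)OO (oxygen relayed through selenium dioxide, O=[Se]=O)
Why: Sharpless SeO2/t-BuOOH allylic oxidation (ene reaction then [2,3]-shift) attacks the (E)-methyl of the most electron-rich, terminal trisubstituted alkene and gives the E allylic alcohol, while the sulfone-flanked alkene is the least reactive.

Step 3
Reactants: 4 (R)-citronellyl bromide [(6R)-8-bromo-2,6-dimethyloct-2-ene]
Product: 5 (2E,6R)-8-bromo-2,6-dimethyloct-2-en-1-ol
Conditions: SeO2 (0.5 eq), t-BuOOH (70% aq., 3 eq), salicylic acid (0.1 eq), CH2Cl2, 0 °C → rt, 24 h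
Reagents that add atoms: tert-butyl hydroperoxide, CC(C)(C)OO (oxygen relayed through selenium dioxide, O=[Se]=O)
Why: the same Sharpless allylic oxidation is E-selective at the isopropylidene terminus and leaves the primary bromide and the C6 stereocentre (future C7′) untouched.

Step 4
Reactants: 5 (2E,6R)-8-bromo-2,6-dimethyloct-2-en-1-ol
Product: 6 (2S,6R)-8-bromo-2,6-dimethyloctan-1-ol
Conditions: H2 (50 bar), [Ir(cod)(L*)][B(C6H3-3,5-(CF3)2)4] (1 mol %), CH2Cl2, 25 °C; L* = bicyclic pyridine–phosphinite P,N ligand, the antipode that reduces (2E,6E)-farnesol to (3R,7R)-hexahydrofarnesol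
Reagents that add atoms: none
Why: iridium-catalysed asymmetric hydrogenation of a trisubstituted alkene (Pfaltz type) under catalyst control; the alkene has the same E pattern as the 6,7-alkene of farnesol, so the same face is hydrogenated and, with the changed CIP priorities (CH2OH ranks first), the new centre is 2S (future C11′).

Step 5
Reactants: 6 (2S,6R)-8-bromo-2,6-dimethyloctan-1-ol
Product: 7 (2S,6R)-2,6-dimethyl-11-(trimethylsilyl)undec-10-yn-1-ol
Conditions: n-BuLi (1.0 eq), THF, −78 °C; then LiCH2C≡CSiMe3 [1-(trimethylsilyl)propyne (1.6 eq), n-BuLi (1.5 eq), TMEDA, THF, −78 → −20 °C], DMPU, −78 °C → rt; H2O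
Reagents that add atoms: 1-(trimethylsilyl)propyne, CC#C[Si](C)(C)C (used as its 3-lithio derivative)
Why: SN2 propargylation of the primary bromide by lithiated 1-(trimethylsilyl)propyne (Corey–Kirst type) adds C2′–C4′ as a silyl-capped alkyne, with the alcohol masked as its lithium alkoxide and both stereocentres untouched.

Step 6
Reactants: 7 (2S,6R)-2,6-dimethyl-11-(trimethylsilyl)undec-10-yn-1-ol
Product: 8 [(6R,10S)-11-iodo-6,10-dimethylundec-1-yn-1-yl]trimethylsilane
Conditions: I2 (1.3 eq), PPh3 (1.3 eq), imidazole (2 eq), CH2Cl2, 0 °C → rt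
Reagents that add atoms: iodine, II
Why: Appel-type (Garegg–Samuelsson) iodination converts the primary alcohol into the iodide by SN2 at CH2, so the adjacent stereocentre is not affected.

Step 7 (key step)
Reactants: 3 (2E,6E,10E)-2,6,10-trimethyl-12-(phenylsulfonyl)dodeca-2,6,10-trien-1-ol, 8 [(6R,10S)-11-iodo-6,10-dimethylundec-1-yn-1-yl]trimethylsilane, 2 (2E,6E)-farnesyl phenyl sulfone
Product: 11 trimethyl[(6R,10S,13E,17E,21E,25E,29E)-6,10,14,18,22,26,30,34-octamethyl-12,24-bis(phenylsulfonyl)pentatriaconta-13,17,21,25,29,33-hexaen-1-yn-1-yl]silane (epimers at C12/C24), via hydroxy sulfone lithium alkoxide 9 (not isolated), via allylic tosylate 10 (not isolated)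
Conditions: 3, n-BuLi (2.05 eq), THF, −78 °C; DMPU (5 eq), 8 (1.05 eq), −78 → −10 °C; TsCl (1.05 eq), −78 → −20 °C; then lithiated 2 [2 (1.3 eq), n-BuLi (1.3 eq), THF, −78 °C] by cannula, −78 → 0 °C; aq. NH4Cl
Reagents that add atoms: none
Why: Proposed new method: a one-flask relay in which farnesyl C1 (an electrophilic carbon in 1) reacts twice with reversed polarity as a sulfonyl-stabilised carbanion, joining carbons that all stem from C–halogen or C–OTs electrophiles; the dilithio derivative of 3 is C-alkylated at the soft sulfonyl carbanion by primary iodide 8 (C12′–C13′) far faster than the lithium alkoxide is O-alkylated, the surviving alkoxide is then tosylated in situ (Stork-type allylic alkoxide sulfonylation), and lithiated 2, too weak a base to deprotonate the already alkylated sulfone, displaces the primary allylic tosylate by SN2 (C24′–C25′); the closest known chemistry is the Biellmann/Julia alkylation of allylic sulfone anions used in polyprenol synthesis, and the two sulfonyl carbons form as epimer mixtures that step 8 erases while C7′ and C11′ are not touched.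

Step 8
Reactants: 11 bis-sulfone silyl enyne
Product: 13 (6R,10S,13E,17E,21E,25E,29E)-6,10,14,18,22,26,30,34-octamethylpentatriaconta-13,17,21,25,29,33-hexaen-1-yne, via silyl enyne 12 (not isolated)
Conditions: Pd(dppp)Cl2 (10 mol %), LiEt3BH (6 eq), THF, 0 °C → rt; then MeOH, K2CO3, rt, same flask
Reagents that add atoms: none
Why: palladium-catalysed hydride desulfonylation of allylic sulfones (Inomata–Kotake type) delivers hydride through a π-allyl–palladium hydride to the carbon that bore sulfur, keeping each trisubstituted alkene in place and E; the silyl cap shields the alkyne from the borohydride and is then removed by methanolysis in the same flask.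

Step 9
Reactants: 14 menadione (2-methyl-1,4-naphthoquinone)
Product: 15 2-(chloromethyl)-3-methyl-1,4-naphthoquinone
Conditions: 37% aq. HCHO, HCl (g), AcOH, rt, dark
Reagents that add atoms: formaldehyde, C=O; hydrogen chloride, Cl
Why: chloromethylation (Blanc type) occurs at the only free quinone C–H position and gives C1′ as a benzylic-type chloride.

Step 10
Reactants: 13 terminal enyne, 15 2-(chloromethyl)-3-methyl-1,4-naphthoquinone
Product: 17 2-methyl-3-[(2E,7R,11S,14E,18E,22E,26E,30E)-3,7,11,15,19,23,27,31,35-nonamethylhexatriaconta-2,14,18,22,26,30,34-heptaen-1-yl]naphthalene-1,4-dione (target), via alkenylalane 16 (not isolated)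
Conditions: Me3Al (2 eq), Cp2ZrCl2 (0.25 eq), ClCH2CH2Cl, rt, 12 h; volatiles removed, THF; 15 (0.9 eq), NiCl2(PPh3)2 (5 mol %)/n-BuLi (10 mol %) (zerovalent nickel), THF, −20 °C → rt
Reagents that add atoms: trimethylaluminium, C[Al](C)C
Why: Negishi zirconium-catalysed syn-methylalumination puts the methyl on C3′ and aluminium on C2′ (E only, about 95:5 regioselectivity), and Lipshutz-type nickel-catalysed coupling of the alkenylalane with the chloromethyl quinone forms C1′–C2′ with retention, so the 2′E alkene is set and the trisubstituted alkenes and both stereocentres are untouched.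

**Compound list**

1 | (2E,6E)-farnesyl bromide | CC(C)=CCC/C(C)=C/CC/C(C)=C/CBr | starting material
2 | (2E,6E)-farnesyl phenyl sulfone | CC(C)=CCC/C(C)=C/CC/C(C)=C/CS(=O)(=O)c1ccccc1 | intermediate
3 | (2E,6E,10E)-2,6,10-trimethyl-12-(phenylsulfonyl)dodeca-2,6,10-trien-1-ol | OC/C(C)=C/CC/C(C)=C/CC/C(C)=C/CS(=O)(=O)c1ccccc1 | intermediate
4 | (R)-citronellyl bromide | CC(C)=CCC[C@@H](C)CCBr | starting material
5 | (2E,6R)-8-bromo-2,6-dimethyloct-2-en-1-ol | OC/C(C)=C/CC[C@@H](C)CCBr | intermediate
6 | (2S,6R)-8-bromo-2,6-dimethyloctan-1-ol | OC[C@@H](C)CCC[C@@H](C)CCBr | intermediate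
7 | (2S,6R)-2,6-dimethyl-11-(trimethylsilyl)undec-10-yn-1-ol | OC[C@@H](C)CCC[C@@H](C)CCCC#C[Si](C)(C)C | intermediate
8 | [(6R,10S)-11-iodo-6,10-dimethylundec-1-yn-1-yl]trimethylsilane | IC[C@@H](C)CCC[C@@H](C)CCCC#C[Si](C)(C)C | intermediate
9 | (2E,6E,10E,14S,18R)-2,6,10,14,18-pentamethyl-12-(phenylsulfonyl)-23-(trimethylsilyl)tricosa-2,6,10-trien-22-yn-1-ol, C12 epimers (formed as its lithium alkoxide) | OC/C(C)=C/CC/C(C)=C/CC/C(C)=C/C(S(=O)(=O)c1ccccc1)C[C@@H](C)CCC[C@@H](C)CCCC#C[Si](C)(C)C | intermediate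
10 | 4-methylbenzenesulfonate (tosylate) of 9 | Cc1ccc(cc1)S(=O)(=O)OC/C(C)=C/CC/C(C)=C/CC/C(C)=C/C(S(=O)(=O)c1ccccc1)C[C@@H](C)CCC[C@@H](C)CCCC#C[Si](C)(C)C | intermediate
11 | trimethyl[(6R,10S,13E,17E,21E,25E,29E)-6,10,14,18,22,26,30,34-octamethyl-12,24-bis(phenylsulfonyl)pentatriaconta-13,17,21,25,29,33-hexaen-1-yn-1-yl]silane, C12/C24 epimers | CC(C)=CCC/C(C)=C/CC/C(C)=C/C(S(=O)(=O)c1ccccc1)C/C(C)=C/CC/C(C)=C/CC/C(C)=C/C(S(=O)(=O)c1ccccc1)C[C@@H](C)CCC[C@@H](C)CCCC#C[Si](C)(C)C | intermediate
12 | trimethyl[(6R,10S,13E,17E,21E,25E,29E)-6,10,14,18,22,26,30,34-octamethylpentatriaconta-13,17,21,25,29,33-hexaen-1-yn-1-yl]silane | CC(C)=CCC/C(C)=C/CC/C(C)=C/CC/C(C)=C/CC/C(C)=C/CC/C(C)=C/CC[C@@H](C)CCC[C@@H](C)CCCC#C[Si](C)(C)C | intermediate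
13 | (6R,10S,13E,17E,21E,25E,29E)-6,10,14,18,22,26,30,34-octamethylpentatriaconta-13,17,21,25,29,33-hexaen-1-yne | CC(C)=CCC/C(C)=C/CC/C(C)=C/CC/C(C)=C/CC/C(C)=C/CC/C(C)=C/CC[C@@H](C)CCC[C@@H](C)CCCC#C | intermediate
14 | menadione | CC1=CC(=O)c2ccccc2C1=O | starting material
15 | 2-(chloromethyl)-3-methyl-1,4-naphthoquinone | ClCC1=C(C)C(=O)c2ccccc2C1=O | intermediate
16 | dimethyl[(1E,6R,10S,13E,17E,21E,25E,29E)-2,6,10,14,18,22,26,30,34-nonamethylpentatriaconta-1,13,17,21,25,29,33-heptaen-1-yl]alumane | CC(C)=CCC/C(C)=C/CC/C(C)=C/CC/C(C)=C/CC/C(C)=C/CC/C(C)=C/CC[C@@H](C)CCC[C@@H](C)CCC/C(C)=C/[Al](C)C | intermediate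
17 | 2-methyl-3-[(2E,7R,11S,14E,18E,22E,26E,30E)-3,7,11,15,19,23,27,31,35-nonamethylhexatriaconta-2,14,18,22,26,30,34-heptaen-1-yl]naphthalene-1,4-dione (CNP0265071.1) | CC(C)=CCC/C(C)=C/CC/C(C)=C/CC/C(C)=C/CC/C(C)=C/CC/C(C)=C/CC[C@@H](C)CCC[C@@H](C)CCC/C(C)=C/CC1=C(C)C(=O)c2ccccc2C1=O | target

**Step count**

Total: 10 steps. Longest linear sequence: 7 steps (steps 3, 4, 5, 6, 7, 8, 10, from 4 to 17).

**Three steps most likely to fail**

Step 7 (one-flask double sulfone coupling). Failure modes are O-alkylation of the dianion, incomplete in-situ tosylation and proton scrambling between sulfones. The fallback removes the free hydroxyl and separates the two bond formations. It sets out from 3 and 8. Dihydropyran with PPTS converts 3 into the tetrahydropyranyl ether F4. Its monolithio derivative (n-BuLi 1.0 eq, THF/DMPU, −78 °C) is alkylated with 8 to give the protected coupling product F5. PPTS in MeOH, which leaves the alkynylsilane alone, releases alcohol 9, this time isolated and purified. PBr3 (Et2O, −10 °C) gives the allylic bromide F6. Lithiated 2 displaces bromide from F6 and the route is rejoined at 11.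

Step 4 (catalyst-controlled hydrogenation of a 2-methyl allylic alcohol). The risk is insufficient facial selectivity with the iridium P,N catalyst. The fallback changes to carboxylate-directed ruthenium hydrogenation and sets out from 5. MnO2 (CH2Cl2) gives the enal (2E,6R)-8-bromo-2,6-dimethyloct-2-enal F1. Pinnick oxidation (NaClO2, NaH2PO4, 2-methyl-2-butene) gives (2E,6R)-8-bromo-2,6-dimethyloct-2-enoic acid F2. Hydrogenation with Ru(OAc)2(H8-BINAP), using the ligand antipode that turns tiglic acid into (S)-2-methylbutanoic acid, gives (2S,6R)-8-bromo-2,6-dimethyloctanoic acid F3. BH3·SMe2 reduces F3 to 6, where the route is rejoined.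

Step 10 (nickel coupling of an alkenylalane with an unprotected quinone). The risks are attack of residual Me3Al on the quinone and catalyst death. The fallback changes the ring–chain bond to a Friedel–Crafts alkylation and sets out from 13 and 14. Alkenylalane 16 is made as before, converted into its alanate with n-BuLi and trapped with paraformaldehyde to give the allylic alcohol (2E,7R,11S,14E,18E,22E,26E,30E)-3,7,11,15,19,23,27,31,35-nonamethylhexatriaconta-2,14,18,22,26,30,34-heptaen-1-ol F7. Menadione 14 is reduced with Na2S2O4 to menadiol F8. BF3·OEt2 in dioxane/EtOAc alkylates F8 with F7 at C3 to give the side-chain naphthohydroquinone F9. Ag2O in Et2O oxidises F9 and the route is rejoined at 17.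

**Further compounds**

F1 | step 4 | (2E,6R)-8-bromo-2,6-dimethyloct-2-enal | O=C/C(C)=C/CC[C@@H](C)CCBr
F2 | step 4 | (2E,6R)-8-bromo-2,6-dimethyloct-2-enoic acid | OC(=O)/C(C)=C/CC[C@@H](C)CCBr
F3 | step 4 | (2S,6R)-8-bromo-2,6-dimethyloctanoic acid | OC(=O)[C@@H](C)CCC[C@@H](C)CCBr
F4 | step 7 | 2-{[(2E,6E,10E)-2,6,10-trimethyl-12-(phenylsulfonyl)dodeca-2,6,10-trien-1-yl]oxy}tetrahydropyran | O(C1CCCCO1)C/C(C)=C/CC/C(C)=C/CC/C(C)=C/CS(=O)(=O)c1ccccc1
F5 | step 7 | tetrahydropyranyl ether of 9 | O(C1CCCCO1)C/C(C)=C/CC/C(C)=C/CC/C(C)=C/C(S(=O)(=O)c1ccccc1)C[C@@H](C)CCC[C@@H](C)CCCC#C[Si](C)(C)C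
F6 | step 7 | allylic bromide from 9, [(6R,10S,13E,17E,21E)-23-bromo-6,10,14,18,22-pentamethyl-12-(phenylsulfonyl)tricosa-13,17,21-trien-1-yn-1-yl]trimethylsilane | BrC/C(C)=C/CC/C(C)=C/CC/C(C)=C/C(S(=O)(=O)c1ccccc1)C[C@@H](C)CCC[C@@H](C)CCCC#C[Si](C)(C)C
F7 | step 10 | (2E,7R,11S,14E,18E,22E,26E,30E)-3,7,11,15,19,23,27,31,35-nonamethylhexatriaconta-2,14,18,22,26,30,34-heptaen-1-ol | CC(C)=CCC/C(C)=C/CC/C(C)=C/CC/C(C)=C/CC/C(C)=C/CC/C(C)=C/CC[C@@H](C)CCC[C@@H](C)CCC/C(C)=C/CO
F8 | step 10 | menadiol (2-methylnaphthalene-1,4-diol) | Cc1cc(O)c2ccccc2c1O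
F9 | step 10 | 2-methyl-3-[(2E,7R,11S,14E,18E,22E,26E,30E)-3,7,11,15,19,23,27,31,35-nonamethylhexatriaconta-2,14,18,22,26,30,34-heptaen-1-yl]naphthalene-1,4-diol | CC(C)=CCC/C(C)=C/CC/C(C)=C/CC/C(C)=C/CC/C(C)=C/CC/C(C)=C/CC[C@@H](C)CCC[C@@H](C)CCC/C(C)=C/Cc1c(C)c(O)c2ccccc2c1O
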